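**Convention.** The indenone of the target is numbered C1 (carbonyl), C2, C3, C3a, C4–C7, C7a. The azulene atoms carry primes. "Guaiazulen-3-yl" means 7-isopropyl-1,4-dimethylazulen-3-yl (systematically 5-isopropyl-3,8-dimethylazulen-1-yl). Compound numbers are those of the steps and of the compound list.

## Analysis of the target

Target 15 is a 1H-inden-1-one. Its five-membered enone ring (C1, C2, C3, C3a, C7a) is fused to a benzene ring (C3a, C4–C7, C7a) that carries a formyl group on C4 and a methyl group on C7. C3 carries a methyl group, and C2 is bonded to C3' of a guaiazulene unit, which is compound 3 less one hydrogen. The molecule has no stereocentre and no stereogenic double bond. The only geometric question arises earlier, in the open-chain alkene that becomes C2=C3. The sensitive groups are the azulene (nucleophilic at C1' and C3', protonated by strong acid, easily oxidised), the aldehyde, and the cross-conjugated indenone, which is a good Michael acceptor. The difficulty lies in the fully substituted C2=C3 bond next to an azulenyl group with a peri methyl on C4', and in the 1,2,3,4-tetrasubstituted benzene ring with three different carbon substituents. The strategy rests on C7a: it is ortho to the C7 methyl, meta to the C4 formyl, and in a ring-opened precursor the only unsubstituted carbon ortho to C3a. At the same time C1' and C3' of the azulene are both substituted, so an acylium ion on C1 has one place to go. Since 3 is commercial with the complete substitution pattern, the azulene is bought and not built.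

## Retrosynthetic reasoning

**C1–C7a.** This bond of 15 is cut first. It is the bond between the ketone carbon and the benzene ring, so it opens the five-membered ring to the cis-β-arylacrylic acid 13, reached through its acid chloride 14. The cut is made here because the acylation site is unambiguous and no adjustment is needed after ring closure. The forward reaction has to acylate a ring that carries a formyl group and must leave the azulene alone. The aryl ring and the carboxyl group must therefore stand cis on the alkene of 13.

**Protecting groups of 13.** The free acid and free aldehyde are traced back to the methyl ester and cyclic acetal 11, with carboxylate 12 as the stage between them. The ester is needed for the carbon–carbon bond formations. The acetal keeps the aldehyde out of the organometallic and hydroxide chemistry. One operation removes both.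

**C3–C3a.** The bond between the alkene carbon and the aryl ring of 11 is cut next. This gives the Z-enol triflate 6 and the aryl boronate 10. A cross-coupling with retention at the alkene carbon carries the geometry of 6 into 11, so the cis relation needed for the key step is set in a small, easily analysed molecule. The forward reaction has to form a tetrasubstituted alkene from an ortho-substituted boronate.

**C–O bond of 6.** The triflate comes from β-keto ester 4 through its chelated enolate 5. The chelate places the enolate oxygen cis to the ester, which is exactly the geometry the coupling must deliver.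

**C3'–Cα.** The bond between the azulene and the α-carbon of 4 is cut to guaiazulene 3 and diazo ester 2. This uses the natural nucleophilicity of C3' of 3, the only free reactive position of its five-membered ring, and brings in the whole four-carbon acetoacetate unit in one step. Compound 2 comes from methyl acetoacetate 1 by diazo transfer.

**Aryl fragment.** Boronate 10 is traced through aryllithium 9 and bromo acetal 8 to 2-bromo-4-methylbenzaldehyde 7. In 7 the bromine is ortho to the formyl group and meta to the methyl group, which maps onto C3a, C4 and C7 of the target.

## Alternatives that were turned down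

**Alternative 1: azulene from a benzenoid ring by intramolecular Buchner expansion.** The disconnection takes the azulene apart. Its seven-membered ring derives from a 5-isopropyl-2-methylphenyl group that is expanded by a tethered carbenoid. In the forward key step Rh2(OAc)4 decomposes diazoketone A2. The carbenoid carbon adds across the ipso–ortho bond away from the methyl group, and the norcaradiene opens to the dihydroazulenone A1. Methyl addition to the ring ketone, dehydration and dehydrogenation would then give the azulenylmethyl aryl ketone A3. Acetal removal and an intramolecular aldol condensation onto the ortho acetyl group would give 15.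
- For it: the starting materials are simple benzenoids and the Buchner reaction is a dependable way to make hydroazulenones. The indenone is closed by an aldol condensation, which needs neither an alkene geometry nor an electrophilic substitution on a formyl-bearing ring. On that point it is stronger than the chosen route.
- Against it: it rebuilds a ring system that 3 supplies ready-made. A1 is a diastereomer mixture whose two sp3 centres must be erased. The methyl addition must distinguish the ring ketone from the side-chain aryl ketone. The aryl part needs a benzene ring with three different masked carbonyl substituents.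
- Comparison: the chosen route accepts a harder ring closure in exchange for convergence, no redox adjustments, and an aryl fragment made in two steps from 7.

**Alternative 2: azulene by (8+2) cycloaddition on the side chain.** The five-membered azulene ring is disconnected to the cycloheptafuranone A4 and the enamine A5. On heating, A5 adds to A4, and loss of carbon dioxide and of the amine gives A3 directly. A3 is the ketone that Alternative 1 reaches only after several more steps.
- For it: this enamine route to 1,3-disubstituted azulenes is established and places the methyl group and the side chain correctly. The endgame is again the aldol closure, so it shares that advantage over the chosen route.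
- Against it: A4 is not a commercial compound. It needs a regiodefined isopropyl- and methyl-substituted troponoid, which takes several steps. The enamine partner carries a second ketone and the same heavily substituted aryl ring as in Alternative 1. The cycloaddition needs high temperature.
- Comparison: the chosen route spends its steps on the one bond that must be made and none on making an azulene.

**Alternative 3: rhodium (2+2+2) benzannulation.** The benzene ring of the indenone is disconnected at C3a–C7a, C4–C5 and C6–C7 to the enediynone A7 and acetylene A8. RhCl(PPh3)3 under A8 would couple the two tethered alkynes with A8 and give the diethyl acetal A6 of the target, closing both rings in one step.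
- For it: it has the highest bond count per step. The tether fixes the positions of the methyl and the masked formyl group. The conditions are neutral and avoid any electrophilic substitution on a deactivated ring. On regiocontrol of the benzene ring and on mildness it is stronger than the chosen route.
- Against it: A7 is a doubly activated ynone and enyne that is far more fragile than acid 13. It needs the same Z alkene geometry as 13. The two alkynes are held by a rigid three-carbon sp2 tether, so the metallacycle is strained. Cross-trimerisation with gaseous A8 competes with oligomerisation. Making A7 from 3 would take about as many steps as the whole chosen route.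
- Comparison: the chosen route offers a stable, crystalline-type acid as precursor and uses only standard operations before the key step.

Key step: step 8

## Route

Assumption: the C2–C3' axis is treated as freely rotating, since the target structure defines no stereo element. The only configuration to control is the alkene geometry of 6, 11 and 13.

Step 1
Reactants: 1 methyl acetoacetate
Product: 2 methyl 2-diazo-3-oxobutanoate
Conditions: 4-acetamidobenzenesulfonyl azide, Et3N, MeCN, 0 °C to rt
Reagents that add atoms: 4-acetamidobenzenesulfonyl azide, CC(=O)Nc1ccc(S(=O)(=O)N=[N+]=[N-])cc1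
Why: Regitz diazo transfer to an active methylene compound; the enolate attacks the terminal azide nitrogen and the adduct collapses to the diazo ester and the sulfonamide, which is filtered off.

Step 2
Reactants: 3 guaiazulene (7-isopropyl-1,4-dimethylazulene); 2 methyl 2-diazo-3-oxobutanoate
Product: 4 methyl 2-(guaiazulen-3-yl)-3-oxobutanoate (racemic, enolisable)
Conditions: Rh2(OAc)4 (2 mol %), ClCH2CH2Cl, 60 °C, slow addition of 2
Reagents that add atoms: none
Why: Rhodium-carbenoid C–H functionalisation of an azulene (formal C–H insertion): the electrophilic acceptor/acceptor carbenoid is attacked by C3', the only free nucleophilic carbon of the five-membered ring, and the tropylium-type zwitterion rearomatises by proton transfer. The new centre is enolisable and is removed in step 3, so its configuration is of no consequence.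

Step 3
Reactants: 4 methyl 2-(guaiazulen-3-yl)-3-oxobutanoate
Product: 6 methyl (2Z)-2-(guaiazulen-3-yl)-3-[(trifluoromethylsulfonyl)oxy]but-2-enoate, via sodium Z-enolate 5 (not isolated)
Conditions: NaH, THF, 0 °C; then N-phenylbis(trifluoromethanesulfonimide), 0 °C to rt
Reagents that add atoms: N-phenylbis(trifluoromethanesulfonimide), O=S(=O)(N(c1ccccc1)S(=O)(=O)C(F)(F)F)C(F)(F)F
Why: Chelation-controlled enol triflation of a β-keto ester: the sodium enolate sits in a six-membered chelate with the enolate oxygen cis to the ester, and O-sulfonylation fixes this as the Z-triflate. The mild imide reagent is chosen over Tf2O to spare the azulene.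

Step 4
Reactants: 7 2-bromo-4-methylbenzaldehyde
Product: 8 2-(2-bromo-4-methylphenyl)-1,3-dioxolane
Conditions: ethylene glycol, p-TsOH·H2O (cat.), toluene, reflux, Dean–Stark
Reagents that add atoms: ethylene glycol, OCCO
Why: Acid-catalysed acetalisation driven by azeotropic removal of water; the acetal masks the aldehyde against the aryllithium of step 5 and the hydroxide of step 7.

Step 5
Reactants: 8 2-(2-bromo-4-methylphenyl)-1,3-dioxolane
Product: 10 2-[2-(1,3-dioxolan-2-yl)-5-methylphenyl]-4,4,5,5-tetramethyl-1,3,2-dioxaborolane, via aryllithium 9 (not isolated)
Conditions: n-BuLi, THF, −78 °C; then 2-isopropoxy-4,4,5,5-tetramethyl-1,3,2-dioxaborolane, −78 °C to rt; aq. NH4Cl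
Reagents that add atoms: 2-isopropoxy-4,4,5,5-tetramethyl-1,3,2-dioxaborolane, CC(C)OB1OC(C)(C)C(C)(C)O1
Why: Bromine–lithium exchange followed by borylation; at −78 °C the exchange is faster than any attack on the acetal, and the aryllithium displaces isopropoxide from the borate ester.

Step 6
Reactants: 6 methyl (2Z)-2-(guaiazulen-3-yl)-3-[(trifluoromethylsulfonyl)oxy]but-2-enoate; 10 2-[2-(1,3-dioxolan-2-yl)-5-methylphenyl]-4,4,5,5-tetramethyl-1,3,2-dioxaborolane
Product: 11 methyl (2Z)-3-[2-(1,3-dioxolan-2-yl)-5-methylphenyl]-2-(guaiazulen-3-yl)but-2-enoate
Conditions: Pd(OAc)2 (5 mol %), SPhos (10 mol %), K3PO4, THF/H2O 10:1, 60 °C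
Reagents that add atoms: none
Why: Suzuki–Miyaura coupling of a β-(triflyloxy)acrylate: zerovalent palladium inserts into the activated C–OTf bond, and transmetalation and reductive elimination proceed with retention, so the aryl group takes the place of the triflate cis to the ester. The bulky electron-rich biaryl phosphine is chosen because a tetrasubstituted alkene is formed from an ortho-substituted boronate.

Step 7
Reactants: 11 methyl (2Z)-3-[2-(1,3-dioxolan-2-yl)-5-methylphenyl]-2-(guaiazulen-3-yl)but-2-enoate
Product: 13 (2Z)-3-(2-formyl-5-methylphenyl)-2-(guaiazulen-3-yl)but-2-enoic acid, via lithium carboxylate acetal 12 (not isolated)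
Conditions: LiOH·H2O, THF/MeOH/H2O, 50 °C; then 2 M aq. HCl to pH 1, THF, rt
Reagents that add atoms: lithium hydroxide, [Li+].[OH-]; water, O
Why: Ester saponification followed by acid-catalysed acetal hydrolysis in the same flask. The ester is cleaved while the aldehyde is still masked, so Cannizzaro and aldol reactions are excluded, and the dilute acid that frees the acid and the aldehyde is too weak to damage the 1,3-disubstituted azulene or the alkene.

Step 8
Reactants: 13 (2Z)-3-(2-formyl-5-methylphenyl)-2-(guaiazulen-3-yl)but-2-enoic acid
Product: 15 2-(guaiazulen-3-yl)-3,7-dimethyl-1-oxo-1H-indene-4-carbaldehyde (CNP0233877.0), via acid chloride 14 (not isolated)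
Conditions: 1-chloro-N,N,2-trimethylprop-1-en-1-amine, CH2Cl2, 0 °C to rt; then 2,6-di-tert-butyl-4-methylpyridine, SnCl4 (2.5 equiv), CH2Cl2, −40 °C to rt
Reagents that add atoms: none
Why: Intramolecular Friedel–Crafts acylation; the closest known reaction type is the cyclodehydration of cis-β-arylacrylic acids to 2,3-disubstituted indenones. The chloroenamine converts the acid into acid chloride 14 under neutral conditions with only an amide as by-product, and SnCl4 then ionises the C–Cl bond to an acylium ion at the future C1. The Z geometry holds this carbon next to the aryl ring, so it attacks the only free ortho carbon, the future C7a, which is activated by the adjacent methyl group and stands meta to the formyl group; the hindered pyridine then takes the proton from the arenium ion. The five-membered ring is closed by electrophilic aromatic substitution, formally a 5-exo-dig attack on the acylium carbon with the C2=C3 and C3a–C7a bonds inside the new ring, and no stereocentre is formed. Site selectivity follows from the substitution pattern, because the other ortho position carries the formyl group. The azulene is left alone because its C1' bears a methyl group and its C3' the side chain, and attack at its C2' would need a four-membered ring. SnCl4 is used in excess because the formyl oxygen binds one equivalent, and the proton scavenger keeps HCl from protonating the azulene or the alkene.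

## Compound list

1 | methyl acetoacetate | COC(=O)CC(C)=O | starting material
2 | methyl 2-diazo-3-oxobutanoate | COC(=O)C(=[N+]=[N-])C(C)=O | intermediate
3 | guaiazulene (7-isopropyl-1,4-dimethylazulene) | c1cc(C)c2cc(C(C)C)ccc(C)c1-2 | starting material
4 | methyl 2-(guaiazulen-3-yl)-3-oxobutanoate (racemic) | COC(=O)C(C(C)=O)c1cc(C)c2cc(C(C)C)ccc(C)c1-2 | intermediate
5 | sodium (Z)-enolate of 4 (enolate oxygen cis to the ester) | C/C([O-])=C(/C(=O)OC)c1cc(C)c2cc(C(C)C)ccc(C)c1-2.[Na+] | intermediate
6 | methyl (2Z)-2-(guaiazulen-3-yl)-3-[(trifluoromethylsulfonyl)oxy]but-2-enoate | C/C(OS(=O)(=O)C(F)(F)F)=C(/C(=O)OC)c1cc(C)c2cc(C(C)C)ccc(C)c1-2 | intermediate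
7 | 2-bromo-4-methylbenzaldehyde | Cc1ccc(C=O)c(Br)c1 | starting material
8 | 2-(2-bromo-4-methylphenyl)-1,3-dioxolane | Cc1ccc(C2OCCO2)c(Br)c1 | intermediate
9 | [2-(1,3-dioxolan-2-yl)-5-methylphenyl]lithium | Cc1ccc(C2OCCO2)c([Li])c1 | intermediate
10 | 2-[2-(1,3-dioxolan-2-yl)-5-methylphenyl]-4,4,5,5-tetramethyl-1,3,2-dioxaborolane | Cc1ccc(C2OCCO2)c(B2OC(C)(C)C(C)(C)O2)c1 | intermediate
11 | methyl (2Z)-3-[2-(1,3-dioxolan-2-yl)-5-methylphenyl]-2-(guaiazulen-3-yl)but-2-enoate | C/C(c1cc(C)ccc1C1OCCO1)=C(/C(=O)OC)c1cc(C)c2cc(C(C)C)ccc(C)c1-2 | intermediate
12 | lithium (2Z)-3-[2-(1,3-dioxolan-2-yl)-5-methylphenyl]-2-(guaiazulen-3-yl)but-2-enoate | C/C(c1cc(C)ccc1C1OCCO1)=C(/C(=O)[O-])c1cc(C)c2cc(C(C)C)ccc(C)c1-2.[Li+] | intermediate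
13 | (2Z)-3-(2-formyl-5-methylphenyl)-2-(guaiazulen-3-yl)but-2-enoic acid | C/C(c1cc(C)ccc1C=O)=C(/C(=O)O)c1cc(C)c2cc(C(C)C)ccc(C)c1-2 | intermediate
14 | (2Z)-3-(2-formyl-5-methylphenyl)-2-(guaiazulen-3-yl)but-2-enoyl chloride | C/C(c1cc(C)ccc1C=O)=C(/C(Cl)=O)c1cc(C)c2cc(C(C)C)ccc(C)c1-2 | intermediate
15 | 2-(guaiazulen-3-yl)-3,7-dimethyl-1-oxo-1H-indene-4-carbaldehyde (CNP0233877.0) | CC1=C(c2cc(C)c3cc(C(C)C)ccc(C)c2-3)C(=O)c2c(C)ccc(C=O)c21 | target

## Step count and least certain steps

Total: 8 steps. Longest linear sequence: 6 steps (steps 1, 2, 3, 6, 7, 8). The aryl branch (steps 4 and 5) joins at step 6.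

**Step 8 (key step).** The most likely failure is ring acylation that is too slow. The formyl group withdraws electron density, and more so once it is bound to SnCl4. That leaves time for acid-induced Z/E equilibration of the alkene, for Lewis-acid-triggered reaction of the activated aldehyde with the neighbouring alkene, or for slow degradation of the azulene. The fallback lowers the oxidation level of the formyl carbon for the ring closure. It sets out from 13 and returns at 15. The aldehyde of 13 would be reduced selectively as its sodium carboxylate (NaBH4, aq. NaOH/MeOH, 0 °C) to (2Z)-2-(guaiazulen-3-yl)-3-[2-(hydroxymethyl)-5-methylphenyl]but-2-enoic acid F1. Acetylation (Ac2O, pyridine, then aqueous work-up to cleave the mixed anhydride) would give the acetoxymethyl acid F2. Its acid chloride F3, made with the same chloroenamine, would be cyclised with SnCl4 and the hindered pyridine to [2-(guaiazulen-3-yl)-3,7-dimethyl-1-oxo-1H-inden-4-yl]methyl acetate F4. In F3 the ring is only weakly deactivated and has no Lewis-basic aldehyde. Methanolysis (K2CO3, MeOH) would give the alcohol 2-(guaiazulen-3-yl)-4-(hydroxymethyl)-3,7-dimethyl-1H-inden-1-one F5, and a buffered Dess–Martin oxidation would give 15.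

**Step 2.** The carbenoid may add to π-bonds of the seven-membered ring (cyclopropanation and ring expansion), or may be slowed at C3' by the peri methyl group so that carbene dimerisation dominates. The fallback uses classical electrophilic substitution. It sets out from 3 and returns at 4. Oxalyl chloride in Et2O at 0 °C would give 2-(guaiazulen-3-yl)-2-oxoacetyl chloride F6, which methanol would convert into methyl 2-(guaiazulen-3-yl)-2-oxoacetate F7. Deoxygenation of the azulenyl ketone through the azulene-stabilised cation (NaBH4, BF3·OEt2) would give methyl 2-(guaiazulen-3-yl)acetate F8. Deprotonation with LiN(SiMe3)2 (2 equiv, THF, −78 °C) and C-acetylation with N-acetylimidazole (a crossed Claisen condensation) would give 4.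

**Step 3.** Chelation control may be lost, which would erode the Z geometry, or the hindered stabilised enolate may be sulfonylated only sluggishly. The fallback changes the leaving group. It sets out from 4 and returns at 11. Z-selective enol tosylation through the lithium chelate (TsCl, N-methylimidazole, LiOH) would give methyl (2Z)-2-(guaiazulen-3-yl)-3-(tosyloxy)but-2-enoate F9. F9 is more robust than the triflate and would be coupled with 10 under the Pd(OAc)2/SPhos conditions of step 6.

**Step 6.** Hydroxide or phosphate may cleave the S–O bond of the triflate and return 4 before the hindered transmetalation takes place. The ortho-substituted boronate may also undergo protodeboronation, or the alkene geometry may scramble at the palladium stage. The fallback is an anhydrous, base-free Negishi coupling. It sets out from 8 and 6 and returns at 11. Aryllithium 9, made from 8 as in step 5, would be transmetalated with ZnCl2 to [2-(1,3-dioxolan-2-yl)-5-methylphenyl]zinc chloride F10. F10 would be coupled with 6 using Pd2(dba)3/SPhos in THF at rt to 50 °C.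

**Step 7.** Acyl substitution at the ester, which is flanked by the twisted azulenyl group and the cis aryl ring, may be slow. Prolonged heating with hydroxide may then allow γ-deprotonation to a dienolate, with loss of alkene geometry or migration of the double bond. The fallback attacks the methyl carbon instead of the carbonyl carbon. It sets out from 11 and returns at 12. Demethylation by an SN2 reaction with LiI in refluxing pyridine would give carboxylate 12 directly, and the acid treatment of step 7 would then give 13.

## Further compounds

F1 | step 8 | (2Z)-2-(guaiazulen-3-yl)-3-[2-(hydroxymethyl)-5-methylphenyl]but-2-enoic acid | C/C(c1cc(C)ccc1CO)=C(/C(=O)O)c1cc(C)c2cc(C(C)C)ccc(C)c1-2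
F2 | step 8 | (2Z)-3-[2-(acetoxymethyl)-5-methylphenyl]-2-(guaiazulen-3-yl)but-2-enoic acid | C/C(c1cc(C)ccc1COC(C)=O)=C(/C(=O)O)c1cc(C)c2cc(C(C)C)ccc(C)c1-2
F3 | step 8 | (2Z)-3-[2-(acetoxymethyl)-5-methylphenyl]-2-(guaiazulen-3-yl)but-2-enoyl chloride | C/C(c1cc(C)ccc1COC(C)=O)=C(/C(Cl)=O)c1cc(C)c2cc(C(C)C)ccc(C)c1-2
F4 | step 8 | [2-(guaiazulen-3-yl)-3,7-dimethyl-1-oxo-1H-inden-4-yl]methyl acetate | CC1=C(c2cc(C)c3cc(C(C)C)ccc(C)c2-3)C(=O)c2c(C)ccc(COC(C)=O)c21
F5 | step 8 | 2-(guaiazulen-3-yl)-4-(hydroxymethyl)-3,7-dimethyl-1H-inden-1-one | CC1=C(c2cc(C)c3cc(C(C)C)ccc(C)c2-3)C(=O)c2c(C)ccc(CO)c21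
F6 | step 2 | 2-(guaiazulen-3-yl)-2-oxoacetyl chloride | O=C(Cl)C(=O)c1cc(C)c2cc(C(C)C)ccc(C)c1-2
F7 | step 2 | methyl 2-(guaiazulen-3-yl)-2-oxoacetate | COC(=O)C(=O)c1cc(C)c2cc(C(C)C)ccc(C)c1-2
F8 | step 2 | methyl 2-(guaiazulen-3-yl)acetate | COC(=O)Cc1cc(C)c2cc(C(C)C)ccc(C)c1-2
F9 | step 3 | methyl (2Z)-2-(guaiazulen-3-yl)-3-(tosyloxy)but-2-enoate | C/C(OS(=O)(=O)c1ccc(C)cc1)=C(/C(=O)OC)c1cc(C)c2cc(C(C)C)ccc(C)c1-2
F10 | step 6 | [2-(1,3-dioxolan-2-yl)-5-methylphenyl]zinc chloride | Cc1ccc(C2OCCO2)c([Zn]Cl)c1
F0 | step 7 | none | none
A1 | alternative 1 | 3-{2-[3-(1,3-dioxolan-2-yl)-6-methyl-2-(2-methyl-1,3-dioxolan-2-yl)phenyl]-2-oxoethyl}-7-isopropyl-4-methyl-3,8a-dihydroazulen-1(2H)-one (diastereomer mixture) | O=C1CC(CC(=O)c3c(C)ccc(C4OCCO4)c3C5(C)OCCO5)C2=C(C)C=CC(C(C)C)=CC12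
A2 | alternative 1 | 1-diazo-6-[3-(1,3-dioxolan-2-yl)-6-methyl-2-(2-methyl-1,3-dioxolan-2-yl)phenyl]-4-(5-isopropyl-2-methylphenyl)hexane-2,6-dione | [N-]=[N+]=CC(=O)CC(CC(=O)c1c(C)ccc(C2OCCO2)c1C1(C)OCCO1)c1cc(C(C)C)ccc1C
A3 | alternative 2 | 1-[3-(1,3-dioxolan-2-yl)-6-methyl-2-(2-methyl-1,3-dioxolan-2-yl)phenyl]-2-(guaiazulen-3-yl)ethanone | O=C(Cc1cc(C)c2cc(C(C)C)ccc(C)c1-2)c1c(C)ccc(C2OCCO2)c1C1(C)OCCO1
A4 | alternative 2 | 5-isopropyl-3,8-dimethyl-2H-cyclohepta[b]furan-2-one | O=C1OC2=C(C)C=CC(C(C)C)=CC2=C1C
A5 | alternative 2 | (3E)-1-[3-(1,3-dioxolan-2-yl)-6-methyl-2-(2-methyl-1,3-dioxolan-2-yl)phenyl]-4-(pyrrolidin-1-yl)but-3-en-1-one | O=C(C/C=C/N1CCCC1)c1c(C)ccc(C2OCCO2)c1C1(C)OCCO1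
A6 | alternative 3 | 4-(diethoxymethyl)-2-(guaiazulen-3-yl)-3,7-dimethyl-1H-inden-1-one | CC1=C(c2cc(C)c3cc(C(C)C)ccc(C)c2-3)C(=O)c2c(C)ccc(C(OCC)OCC)c21
A7 | alternative 3 | (5Z)-9,9-diethoxy-5-(guaiazulen-3-yl)-6-methylnon-5-ene-2,7-diyn-4-one | CC#CC(=O)/C(c1cc(C)c2cc(C(C)C)ccc(C)c1-2)=C(/C)C#CC(OCC)OCC
A8 | alternative 3 | acetylene | C#C
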